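The ratio I want for this flask is substrate lost to side product against substrate reaching target, counted while solid still feeds the solution, because the partner charge of the next run hangs on it.

solid substrate 1.0 M; partner 1.30 M (in portions, 4); protic impurity 0.500 M; time 1.5 h; the portions of partner follow each other after 1.0 s, the first at the start

    solid substrate ⇌ dissolved substrate, rate k1*(cs1 - [dissolved substrate]) while solid is left; crystals form when [dissolved substrate] > cs1 (cs1 = 0.29 M, k1 = 3.58 s⁻¹)
    dissolved substrate + partner → target (k2 = 4.39 M⁻¹ s⁻¹)
    2 dissolved substrate → side product (k3 = 11.2 M⁻¹ s⁻¹)
    solid product ⇌ target, rate k4*(cs4 - [target]) while solid is left; crystals form when [target] > cs4 (cs4 = 13 mM, k4 = 0.726 s⁻¹)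
    partner + protic impurity → quenched reagent (k5 = 0.104 M⁻¹ s⁻¹)
    target ⇌ isomer of the product (K6 = 2.9, k6 = 0.0234 s⁻¹)
    partner → decomposed reagent (k7 = 0.0598 s⁻¹)

- percent here means solid substrate units held: one side product counts as two
- what is said of target includes solid product
- a doubled species enters its step squared and goes two at a time
- solid substrate, solid product is a solid; its amount is given per volume of the solution
- at the start none of the solid substrate is in solution
- what has only dissolved of solid substrate counts as not reacted
- the reaction counts as stopped when no species that holds the solid substrate changes by six tenths of a point or more over the second half of the time
- run time (flask): 1.5 h

- why nothing more happens at 1.5 h, or that something still does (for what has run out or reacted, a solid counts together with what of it has only dissolved) (all of the solid substrate has reacted / forward and back rates have come level / it is still moving)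
- part of the solid substrate that has turned into other species by 1.5 h (what has only dissolved does not count)
- target at 1.5 h, in percent of the solid substrate charged
- side product at 1.5 h, in percent of the solid substrate charged

Partner looks like excess at 1.30 equivalents, so I am tempted to trim it. Under the first portion, [partner] is 0.325 M. I set dissolution equal to what the two steps consume, with [partner] held at that value. The resulting quadratic gives [dissolved substrate] = 0.131 M, less than the solubility 0.29 M. Dimerisation then consumes substrate at 2 × 11.2 M⁻¹ s⁻¹ × [dissolved substrate]² and coupling at 4.39 M⁻¹ s⁻¹ × [dissolved substrate] × [partner]. Their quotient is 2.05, the substrate lost to side product per substrate reaching target; this is the branch ratio, a selectivity factor.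

This balance puts the net inflow at 0.570 M s⁻¹, which reckons the solid cleared in 1.75 s, or 1.75 portion intervals, so by my count the solid meets two portions and is gone before the third lands. Partner sags under the first portion and jumps with the second, so I trust the ratio to a few points only. It sends 32.7% of the substrate towards target and 67.2% to side product. I expect dissolved target to stay near its solubility, and the step to the isomer relaxes with a half-life of 0.367 min, short against the 1.5 h of the run, so the isomer takes about 3.77%, and I commit to 28.9% target at full conversion. That target line needs 0.327 M of partner, less than the 1.30 M charged. But [partner] under the first portion goes with the charge, and it stands in the ratio's denominator, so I leave the charge and its portions as they are in the next run.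

The forecast gives 100% conversion (99.5% to 100%), 32% target (27% to 38%) and 64% side product (57% to 69%), and it ends with "all of the solid substrate has reacted". Its ground is that “the squared dimerisation takes most of the substrate in the first two seconds or so”. My target is lower and my side product higher, both inside its ranges.

In this flask, all of the solid substrate has reacted: conversion is 100%, with 31.3% target and 64.9% side product. With the step to the isomer struck out, target in this flask reads 35.1%. The neighbour flask charges 0.78 M of partner, so its first portion is 0.195 M. The same balance gives [dissolved substrate] = 0.138 M and a branch ratio of 3.61 against 2.05, which puts 78.3% on side product. That neighbour flask ends with 20.6% target and 75.6% side product.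

(The rate constants belong to no real substance; the rest is arithmetic.)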